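## Retrosynthetic overview

1. Feature used: ring B, the benzene ring of the dihydrobenzofuran (C3a, C4, C5, C6, C7, C7a), bears O1 on C7a, a hydroxyl on C7 and the flavonol carbon on C4. It is opened to the triene C3a=C7a / C7=C6 / C5=C4 hanging on an enantiopure trans-2,3-dihydrofuran (O1, C2, C3, C3a, C7a), so that C3a–C4 is made by 6π-electrocyclisation and the arene by dehydrogenation.
2. Flavonol: rings A and C are cut back to a 2'-hydroxychalcone (Algar–Flynn–Oyamada oxidation) from the C4 aldehyde and a dibenzyl ether of 2',4',6'-trihydroxyacetophenone.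
3. Triene: C5=C4 by Wittig reaction of an (E)-3-benzyloxy enal; its C7–O bond and C7=C6 geometry come from oxa-Michael addition of benzyl alcohol to an ynal; the alkyne is put on C7a by acetylide addition to a trans γ-lactone and dehydration.
4. Stereocentres C2 and C3: iridium-catalysed anti-(hydroxymethyl)allylation of O-benzylvanillin with the cyclic carbonate of cis-but-2-ene-1,4-diol; hydroboration and oxidative lactonisation then give the lactone.
5. Order of ring formation: dihydrofuran ring (steps 6 and 7), ring B (step 12), ring C (step 17); ring A and the guaiacyl ring are bought.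

Key step: step 12

## Remarks

- Atom labels (O1, C2, C3, C3a, C4 to C7, C7a) are those of the dihydrobenzofuran of the target and are used for the same atoms in all intermediates. Ar = 4-(benzyloxy)-3-methoxyphenyl; TIPS = tri(propan-2-yl)silyl.
- Assumption: the (R)-configured ligand is taken to give the (1R,2S) diol in step 3; should the sense of induction be the opposite, the (S)-ligand is used.
- The C7 oxygen is carried as a benzyl enol ether and not as a silyl enol ether made by enolate silylation. Enolate trapping would be expected to place the oxygen, not C7a, cis to C5. A halogen or acid catalyst that could correct this would attack both enol ethers. An aryl silyl ether would also not survive the hydroxide of steps 16 and 17.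
- The C7a–C7 bond is made from the lactone and an acetylide and not by metalation of a dihydrofuran. The benzylic C2–H and the benzyl ether would compete for the base, and a glutaconyl acylating agent would be deprotonated at its doubly activated methylene.
- The oxidant of the key step is added only after ring closure, because DDQ attacks enol ethers.

## Route

Step 1
Reactants: 1 vanillin (4-hydroxy-3-methoxybenzaldehyde)
Product: 2 4-(benzyloxy)-3-methoxybenzaldehyde
Conditions: BnBr, K2CO3, DMF, rt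
Reagents that add atoms: benzyl bromide, BrCc1ccccc1
Why: Williamson ether synthesis on the phenoxide; the benzyl ether is stable to every base, hydride and oxidant used before the final hydrogenolysis.

Step 2
Reactants: 3 (Z)-but-2-ene-1,4-diol
Product: 4 4,7-dihydro-1,3-dioxepin-2-one
Conditions: 1,1'-carbonyldiimidazole, CH2Cl2 (0.05 M), 0 °C → rt
Reagents that add atoms: 1,1'-carbonyldiimidazole, O=C(n1ccnc1)n1ccnc1
Why: Twofold acyl substitution (carbonate formation); the Z-alkene holds both hydroxyls on one side, so the seven-membered ring should close in preference to oligomers under dilution.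

Step 3
Reactants: 2 4-(benzyloxy)-3-methoxybenzaldehyde; 4 4,7-dihydro-1,3-dioxepin-2-one
Product: 5 (1R,2S)-1-Ar-2-ethenylpropane-1,3-diol
Conditions: preformed π-allyliridium C,O-benzoate complex from [Ir(cod)Cl]2, (R)-SEGPHOS, 4-cyano-3-nitrobenzoic acid and allyl acetate (5 mol %), K3PO4 (cat.), i-PrOH (2 equiv), THF, 70 °C
Reagents that add atoms: none
Why: Transfer-hydrogenative carbonyl (hydroxymethyl)allylation of the Krische type: ionisation of 4 with loss of CO2 gives an (E)-σ-allyliridium species that adds to the aldehyde through a closed chair transition state, which sets the anti relation of C2 and C3, while the chiral bisphosphine selects the aldehyde face and so the (1R,2S) series.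

Step 4
Reactants: 5 (1R,2S)-1-Ar-2-ethenylpropane-1,3-diol
Product: 6 (1R,2S)-1-Ar-2-(TIPS-oxymethyl)but-3-en-1-ol
Conditions: TIPSCl, imidazole, DMF, 0 °C
Reagents that add atoms: chlorotri(propan-2-yl)silane, CC(C)[Si](Cl)(C(C)C)C(C)C
Why: Silylation; the bulky silyl chloride should react at the primary hydroxyl and leave the hindered benzylic secondary one free.

Step 5
Reactants: 6 (1R,2S)-1-Ar-2-(TIPS-oxymethyl)but-3-en-1-ol
Product: 8 (1R,2S)-1-Ar-2-(TIPS-oxymethyl)butane-1,4-diol, via B-alkyl-9-borabicyclo[3.3.1]nonane adduct 7 (not isolated)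
Conditions: 9-BBN dimer, THF, 0 °C → rt; then NaOH (aq.), H2O2, 0 °C
Reagents that add atoms: hydrogen peroxide, OO
Why: Brown hydroboration–oxidation; 9-BBN adds anti-Markovnikov to the terminal alkene and oxidation with retention gives the primary alcohol without touching C2 or C3.

Step 6
Reactants: 8 (1R,2S)-1-Ar-2-(TIPS-oxymethyl)butane-1,4-diol
Product: 10 (4S,5R)-5-Ar-4-(TIPS-oxymethyl)oxolan-2-one, via lactol 9 (not isolated)
Conditions: TEMPO (10 mol %), PhI(OAc)2 (2.5 equiv), CH2Cl2, rt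
Reagents that add atoms: none
Why: Oxoammonium (TEMPO) oxidation: the primary alcohol is oxidised faster than the secondary one, the hydroxy aldehyde closes to the lactol and this is oxidised on to the trans γ-lactone (oxidative lactonisation of a 1,4-diol).

Step 7
Reactants: 10 (4S,5R)-5-Ar-4-(TIPS-oxymethyl)oxolan-2-one
Product: 13 (2R,3S)-2-Ar-3-(TIPS-oxymethyl)-5-[(trimethylsilyl)ethynyl]-2,3-dihydrofuran, via lithium hemiketal alkoxide 11 (not isolated), via hemiketal methanesulfonate 12 (not isolated)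
Conditions: ethynyl(trimethyl)silane, n-BuLi, THF, −78 °C; then 10, −78 °C; then MsCl, Et3N, −78 → 0 °C
Reagents that add atoms: ethynyl(trimethyl)silane, C#C[Si](C)(C)C
Why: 1,2-Addition of the lithium acetylide to the lactone carbonyl gives a cyclic tetrahedral alkoxide that stays closed at −78 °C, and its sulfonylation, loss of methanesulfonate through the oxocarbenium ion and deprotonation at C3a (the only β-hydrogens) give the endocyclic enol ether, as in the preparation of 1-C-alkynyl glycals from sugar lactones; trapping before work-up keeps the benzylic C2–O bond out of any open-chain hydroxy ynone.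

Step 8
Reactants: 13 (2R,3S)-2-Ar-3-(TIPS-oxymethyl)-5-[(trimethylsilyl)ethynyl]-2,3-dihydrofuran
Product: 14 (2R,3S)-2-Ar-5-ethynyl-3-(TIPS-oxymethyl)-2,3-dihydrofuran
Conditions: K2CO3 (cat.), MeOH/THF, 0 °C → rt
Reagents that add atoms: none
Why: Methoxide-mediated protodesilylation of the alkynylsilane; the TIPS ether and the enol ether are inert to this weak base.

Step 9
Reactants: 14 (2R,3S)-2-Ar-5-ethynyl-3-(TIPS-oxymethyl)-2,3-dihydrofuran
Product: 16 3-[(4S,5R)-5-Ar-4-(TIPS-oxymethyl)-4,5-dihydrofuran-2-yl]prop-2-ynal, via lithium acetylide 15 (not isolated)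
Conditions: n-BuLi (1.0 equiv), THF, −78 °C; DMF, −78 → 0 °C; inverse quench into cold aq. KH2PO4
Reagents that add atoms: N,N-dimethylformamide, CN(C)C=O
Why: Formylation of a lithium acetylide with DMF; the acetylenic C–H is removed far faster than any other proton, and the buffered inverse quench should release the ynal without conjugate addition of dimethylamine or hydrolysis of the enol ether.

Step 10
Reactants: 16 3-[(4S,5R)-5-Ar-4-(TIPS-oxymethyl)-4,5-dihydrofuran-2-yl]prop-2-ynal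
Product: 17 (2E)-3-(benzyloxy)-3-[(4S,5R)-5-Ar-4-(TIPS-oxymethyl)-4,5-dihydrofuran-2-yl]prop-2-enal
Conditions: BnOH (1.1 equiv), DABCO (10 mol %), CH2Cl2, 0 °C → rt
Reagents that add atoms: benzyl alcohol, OCc1ccccc1
Why: Amine-catalysed oxa-Michael addition to the ynal; the addition is reversible under the conditions, so the product should settle in the geometry usual for 3-alkoxy enals and enones, alkoxy group anti to the carbonyl (E), which is the geometry that holds C7a cis to C5.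

Step 11
Reactants: 17 (2E)-3-(benzyloxy)-3-[(4S,5R)-5-Ar-4-(TIPS-oxymethyl)-4,5-dihydrofuran-2-yl]prop-2-enal
Product: 18 methyl (2E,4E)-5-(benzyloxy)-5-[(4S,5R)-5-Ar-4-(TIPS-oxymethyl)-4,5-dihydrofuran-2-yl]penta-2,4-dienoate
Conditions: Ph3P=CHCO2Me, toluene, 60 °C
Reagents that add atoms: methyl (triphenyl-λ5-phosphanylidene)acetate, COC(=O)C=P(c1ccccc1)(c1ccccc1)c1ccccc1
Why: Wittig olefination with a stabilised ylide should give the (2E)-enoate under neutral conditions that leave the enol ether geometry and both enol ethers intact.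

Step 12
Reactants: 18 methyl (2E,4E)-5-(benzyloxy)-5-[(4S,5R)-5-Ar-4-(TIPS-oxymethyl)-4,5-dihydrofuran-2-yl]penta-2,4-dienoate
Product: 20 methyl (2R,3S)-2-Ar-7-(benzyloxy)-3-(TIPS-oxymethyl)-2,3-dihydro-1-benzofuran-4-carboxylate, via cis-3a,4-dihydro intermediate 19 (not isolated)
Conditions: degassed o-xylene (0.01 M), 140 °C, sealed tube; then 0 °C, DDQ (1.05 equiv)
Reagents that add atoms: none
Why: On heating, the triene (C3a=C7a, C7=C6, C5=C4) reaches its coiled s-cis,s-cis conformer and undergoes a thermal disrotatory six-electron electrocyclisation that joins C3a to C4 and gives cyclohexadiene 19; DDQ, added only after closure is complete, then takes hydride from the doubly allylic C3a–H (cation stabilised by the C7 oxygen) and a proton leaves C4, so the arene forms with O1, the C7 benzyl ether and the C4 ester in place. The closest known reaction type is the hexatriene-to-cyclohexadiene closure of 2-oxygenated trienes followed by quinone dehydrogenation to the arene. Ring B is the one ring closed, in a pericyclic 6π mode with suprafacial bonding at both termini. No lasting stereocentre is made: in 19 the two outside groups (C3 on C3a, CO2Me on C4) turn to the same face, so 3a-H and 4-H are cis, and C4 should add to the face of C3a away from the CH2OTIPS group, but both centres become sp2 on oxidation. The step needs C7a and C5 cis on C7=C6, which the (E)-benzyl enol ether from steps 10 and 11 provides, and it needs the oxidant to stop at the arene, which one equivalent of DDQ at 0 °C should secure because a cyclohexadiene is dehydrogenated far faster than the C2–H/C3–H pair of a dihydrobenzofuran or a benzyl ether. C2 and C3 lie outside the reacting π-system and carry no acidic hydrogen, so they should keep the (2R,3S) configuration.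

Step 13
Reactants: 20 methyl (2R,3S)-2-Ar-7-(benzyloxy)-3-(TIPS-oxymethyl)-2,3-dihydro-1-benzofuran-4-carboxylate
Product: 21 [(2R,3S)-2-Ar-7-(benzyloxy)-3-(TIPS-oxymethyl)-2,3-dihydro-1-benzofuran-4-yl]methanol
Conditions: i-Bu2AlH (2.5 equiv), CH2Cl2, −78 → 0 °C; aq. potassium sodium tartrate
Reagents that add atoms: none
Why: Hydride reduction of the aryl ester to the benzylic alcohol; silyl and benzyl ethers are inert.

Step 14
Reactants: 21 [(2R,3S)-2-Ar-7-(benzyloxy)-3-(TIPS-oxymethyl)-2,3-dihydro-1-benzofuran-4-yl]methanol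
Product: 22 (2R,3S)-2-Ar-7-(benzyloxy)-3-(TIPS-oxymethyl)-2,3-dihydro-1-benzofuran-4-carbaldehyde
Conditions: MnO2 (activated, excess), CH2Cl2, rt
Reagents that add atoms: none
Why: Selective oxidation of a benzylic alcohol with activated MnO2, which should stop at the aldehyde and not touch C2–H or C3–H.

Step 15
Reactants: 23 1-(2,4,6-trihydroxyphenyl)ethan-1-one
Product: 24 1-[2,4-bis(benzyloxy)-6-hydroxyphenyl]ethan-1-one
Conditions: BnBr (2.1 equiv), K2CO3, DMF, rt
Reagents that add atoms: benzyl bromide, BrCc1ccccc1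
Why: Williamson etherification; the hydroxyl that is hydrogen-bonded to the acetyl carbonyl is the least nucleophilic and should stay free for ring C.

Step 16
Reactants: 22 (2R,3S)-2-Ar-7-(benzyloxy)-3-(TIPS-oxymethyl)-2,3-dihydro-1-benzofuran-4-carbaldehyde; 24 1-[2,4-bis(benzyloxy)-6-hydroxyphenyl]ethan-1-one
Product: 25 (2E)-1-[2,4-bis(benzyloxy)-6-hydroxyphenyl]-3-[(2R,3S)-2-Ar-7-(benzyloxy)-3-(TIPS-oxymethyl)-2,3-dihydro-1-benzofuran-4-yl]prop-2-en-1-one
Conditions: KOH (aq. 50 %), EtOH/THF, rt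
Reagents that add atoms: none
Why: Claisen–Schmidt condensation; the aldehyde has no α-hydrogen and dehydration of the aldol should give the (E)-chalcone, while benzyl and TIPS ethers withstand the hydroxide.

Step 17
Reactants: 25 the (E)-chalcone
Product: 26 5,7-bis(benzyloxy)-2-[(2R,3S)-2-Ar-7-(benzyloxy)-3-(TIPS-oxymethyl)-2,3-dihydro-1-benzofuran-4-yl]-3-hydroxy-4H-chromen-4-one
Conditions: H2O2 (30 %), NaOH (aq.), MeOH/THF, 0 °C → rt
Reagents that add atoms: hydrogen peroxide, OO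
Why: Algar–Flynn–Oyamada oxidation; alkaline hydrogen peroxide converts the 2'-hydroxychalcone by oxidative cyclisation into the 3-hydroxyflavone, ring C closing through bond formation between the phenoxide oxygen and the β-carbon.

Step 18
Reactants: 26 the TIPS-protected tetrabenzyl flavonol
Product: 27 5,7-bis(benzyloxy)-2-[(2R,3S)-2-Ar-7-(benzyloxy)-3-(hydroxymethyl)-2,3-dihydro-1-benzofuran-4-yl]-3-hydroxy-4H-chromen-4-one
Conditions: HF·pyridine, pyridine, THF, 0 °C → rt
Reagents that add atoms: none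
Why: Fluoride-driven cleavage of the silyl ether under buffered conditions that leave benzyl ethers and the flavonol untouched.

Step 19
Reactants: 27 the tetrabenzyl flavonol
Product: 28 3,5,7-trihydroxy-2-[(2R,3S)-7-hydroxy-2-(4-hydroxy-3-methoxyphenyl)-3-(hydroxymethyl)-2,3-dihydro-1-benzofuran-4-yl]-4H-chromen-4-one
Conditions: H2 (1 atm), Pd/C (10 %), THF/MeOH, rt
Reagents that add atoms: none
Why: Hydrogenolysis of the four aryl benzyl ethers over Pd/C; these should be cleaved faster than the cyclic benzylic C2–O1 bond and the chromenone double bond, so the reaction is stopped after four equivalents of hydrogen.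

## Compound list

1 | vanillin | COc1cc(C=O)ccc1O | starting material
2 | 4-(benzyloxy)-3-methoxybenzaldehyde | COc1cc(C=O)ccc1OCc1ccccc1 | intermediate
3 | (Z)-but-2-ene-1,4-diol | OC/C=C\CO | starting material
4 | 4,7-dihydro-1,3-dioxepin-2-one | O=C1OC/C=C\CO1 | intermediate
5 | (1R,2S)-1-Ar-2-ethenylpropane-1,3-diol | COc1cc([C@H](O)[C@H](CO)C=C)ccc1OCc1ccccc1 | intermediate
6 | (1R,2S)-1-Ar-2-(TIPS-oxymethyl)but-3-en-1-ol | COc1cc([C@H](O)[C@H](CO[Si](C(C)C)(C(C)C)C(C)C)C=C)ccc1OCc1ccccc1 | intermediate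
7 | B-alkyl-9-borabicyclo[3.3.1]nonane adduct of 6 (boron on the terminal carbon, hydroxyl shown free) | COc1cc([C@H](O)[C@H](CO[Si](C(C)C)(C(C)C)C(C)C)CCB2C3CCCC2CCC3)ccc1OCc1ccccc1 | intermediate (not isolated)
8 | (1R,2S)-1-Ar-2-(TIPS-oxymethyl)butane-1,4-diol | COc1cc([C@H](O)[C@H](CO[Si](C(C)C)(C(C)C)C(C)C)CCO)ccc1OCc1ccccc1 | intermediate
9 | (4S,5R)-5-Ar-4-(TIPS-oxymethyl)oxolan-2-ol, both anomers | COc1cc([C@@H]2OC(O)C[C@H]2CO[Si](C(C)C)(C(C)C)C(C)C)ccc1OCc1ccccc1 | intermediate (not isolated)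
10 | (4S,5R)-5-Ar-4-(TIPS-oxymethyl)oxolan-2-one | COc1cc([C@@H]2OC(=O)C[C@H]2CO[Si](C(C)C)(C(C)C)C(C)C)ccc1OCc1ccccc1 | intermediate
11 | lithium (4S,5R)-5-Ar-4-(TIPS-oxymethyl)-2-[(trimethylsilyl)ethynyl]oxolan-2-olate, both C2 epimers | [Li+].COc1cc([C@@H]2OC([O-])(C#C[Si](C)(C)C)C[C@H]2CO[Si](C(C)C)(C(C)C)C(C)C)ccc1OCc1ccccc1 | intermediate (not isolated)
12 | (4S,5R)-5-Ar-4-(TIPS-oxymethyl)-2-[(trimethylsilyl)ethynyl]oxolan-2-yl methanesulfonate, both C2 epimers | COc1cc([C@@H]2OC(OS(C)(=O)=O)(C#C[Si](C)(C)C)C[C@H]2CO[Si](C(C)C)(C(C)C)C(C)C)ccc1OCc1ccccc1 | intermediate (not isolated)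
13 | (2R,3S)-2-Ar-3-(TIPS-oxymethyl)-5-[(trimethylsilyl)ethynyl]-2,3-dihydrofuran | COc1cc([C@@H]2OC(C#C[Si](C)(C)C)=C[C@H]2CO[Si](C(C)C)(C(C)C)C(C)C)ccc1OCc1ccccc1 | intermediate
14 | (2R,3S)-2-Ar-5-ethynyl-3-(TIPS-oxymethyl)-2,3-dihydrofuran | COc1cc([C@@H]2OC(C#C)=C[C@H]2CO[Si](C(C)C)(C(C)C)C(C)C)ccc1OCc1ccccc1 | intermediate
15 | lithium acetylide of 14 | [Li+].COc1cc([C@@H]2OC(C#[C-])=C[C@H]2CO[Si](C(C)C)(C(C)C)C(C)C)ccc1OCc1ccccc1 | intermediate (not isolated)
16 | 3-[(4S,5R)-5-Ar-4-(TIPS-oxymethyl)-4,5-dihydrofuran-2-yl]prop-2-ynal | COc1cc([C@@H]2OC(C#CC=O)=C[C@H]2CO[Si](C(C)C)(C(C)C)C(C)C)ccc1OCc1ccccc1 | intermediate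
17 | (2E)-3-(benzyloxy)-3-[(4S,5R)-5-Ar-4-(TIPS-oxymethyl)-4,5-dihydrofuran-2-yl]prop-2-enal | COc1cc([C@@H]2OC(/C(OCc3ccccc3)=C\C=O)=C[C@H]2CO[Si](C(C)C)(C(C)C)C(C)C)ccc1OCc1ccccc1 | intermediate
18 | methyl (2E,4E)-5-(benzyloxy)-5-[(4S,5R)-5-Ar-4-(TIPS-oxymethyl)-4,5-dihydrofuran-2-yl]penta-2,4-dienoate | COc1cc([C@@H]2OC(/C(OCc3ccccc3)=C\C=C\C(=O)OC)=C[C@H]2CO[Si](C(C)C)(C(C)C)C(C)C)ccc1OCc1ccccc1 | intermediate (key-step precursor)
19 | methyl (2R,3S)-2-Ar-7-(benzyloxy)-3-(TIPS-oxymethyl)-2,3,3a,4-tetrahydro-1-benzofuran-4-carboxylate, 3a-H trans to 3-H and cis to 4-H (diastereomer expected to predominate) | COc1cc([C@@H]2OC3=C(OCc4ccccc4)C=C[C@H](C(=O)OC)[C@@H]3[C@H]2CO[Si](C(C)C)(C(C)C)C(C)C)ccc1OCc1ccccc1 | intermediate (not isolated)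
20 | methyl (2R,3S)-2-Ar-7-(benzyloxy)-3-(TIPS-oxymethyl)-2,3-dihydro-1-benzofuran-4-carboxylate | COc1cc([C@@H]2Oc3c(OCc4ccccc4)ccc(C(=O)OC)c3[C@H]2CO[Si](C(C)C)(C(C)C)C(C)C)ccc1OCc1ccccc1 | intermediate (key-step product)
21 | [(2R,3S)-2-Ar-7-(benzyloxy)-3-(TIPS-oxymethyl)-2,3-dihydro-1-benzofuran-4-yl]methanol | COc1cc([C@@H]2Oc3c(OCc4ccccc4)ccc(CO)c3[C@H]2CO[Si](C(C)C)(C(C)C)C(C)C)ccc1OCc1ccccc1 | intermediate
22 | (2R,3S)-2-Ar-7-(benzyloxy)-3-(TIPS-oxymethyl)-2,3-dihydro-1-benzofuran-4-carbaldehyde | COc1cc([C@@H]2Oc3c(OCc4ccccc4)ccc(C=O)c3[C@H]2CO[Si](C(C)C)(C(C)C)C(C)C)ccc1OCc1ccccc1 | intermediate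
23 | 1-(2,4,6-trihydroxyphenyl)ethan-1-one | CC(=O)c1c(O)cc(O)cc1O | starting material
24 | 1-[2,4-bis(benzyloxy)-6-hydroxyphenyl]ethan-1-one | CC(=O)c1c(O)cc(OCc2ccccc2)cc1OCc1ccccc1 | intermediate
25 | (2E)-1-[2,4-bis(benzyloxy)-6-hydroxyphenyl]-3-[(2R,3S)-2-Ar-7-(benzyloxy)-3-(TIPS-oxymethyl)-2,3-dihydro-1-benzofuran-4-yl]prop-2-en-1-one | COc1cc([C@@H]2Oc3c(OCc4ccccc4)ccc(/C=C/C(=O)c4c(O)cc(OCc5ccccc5)cc4OCc4ccccc4)c3[C@H]2CO[Si](C(C)C)(C(C)C)C(C)C)ccc1OCc1ccccc1 | intermediate
26 | 5,7-bis(benzyloxy)-2-[(2R,3S)-2-Ar-7-(benzyloxy)-3-(TIPS-oxymethyl)-2,3-dihydro-1-benzofuran-4-yl]-3-hydroxy-4H-chromen-4-one | COc1cc([C@@H]2Oc3c(OCc4ccccc4)ccc(-c4oc5cc(OCc6ccccc6)cc(OCc6ccccc6)c5c(=O)c4O)c3[C@H]2CO[Si](C(C)C)(C(C)C)C(C)C)ccc1OCc1ccccc1 | intermediate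
27 | 5,7-bis(benzyloxy)-2-[(2R,3S)-2-Ar-7-(benzyloxy)-3-(hydroxymethyl)-2,3-dihydro-1-benzofuran-4-yl]-3-hydroxy-4H-chromen-4-one | COc1cc([C@@H]2Oc3c(OCc4ccccc4)ccc(-c4oc5cc(OCc6ccccc6)cc(OCc6ccccc6)c5c(=O)c4O)c3[C@H]2CO)ccc1OCc1ccccc1 | intermediate
28 | 3,5,7-trihydroxy-2-[(2R,3S)-7-hydroxy-2-(4-hydroxy-3-methoxyphenyl)-3-(hydroxymethyl)-2,3-dihydro-1-benzofuran-4-yl]-4H-chromen-4-one | COc1cc([C@@H]2Oc3c(O)ccc(-c4oc5cc(O)cc(O)c5c(=O)c4O)c3[C@H]2CO)ccc1O | target

## Step count and risks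

Total step count: 19 (steps 1 to 19).
Longest linear sequence: 17 steps (1, 3 to 14, 16 to 19, from vanillin).

Step 12. What may go wrong: the conjugation that runs from the C7 oxygen to the ester is lost on closure, so the ring closure may need a temperature at which the triene adds to itself in a [4+2] sense or drifts in its C7=C6 geometry, and DDQ would then meet unreacted enol ether. The fallback sets out from 18 and comes back to the route at 21; it takes the ester out of conjugation before the pericyclic step, so that the ring is closed at the alcohol oxidation level. i-Bu2AlH (CH2Cl2, −78 °C) should reduce 18 to (2E,4E)-5-(benzyloxy)-5-[(4S,5R)-5-Ar-4-(TIPS-oxymethyl)-4,5-dihydrofuran-2-yl]penta-2,4-dien-1-ol F1, and TBSCl with imidazole (DMF, 0 °C) should give its tert-butyldimethylsilyl ether F2. This triene, which has no acceptor and is a plain 2,3-dioxygenated hexatriene, should close in toluene at about 110 °C to the cis-3a,4-dihydro intermediate F3, and DDQ (1.05 equiv, 0 °C) should give (2R,3S)-2-Ar-7-(benzyloxy)-4-(tert-butyldimethylsilyloxymethyl)-3-(TIPS-oxymethyl)-2,3-dihydro-1-benzofuran F4. PPTS in ethanol at rt should cleave the primary benzylic TBS ether and leave the TIPS ether, which returns alcohol 21.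

Step 17. What may go wrong: with a 6'-alkoxy group on ring A and an ortho-substituted ring B, the oxidised enone may be closed at the α-carbon, so that five-membered ring closure to an aurone competes with flavonol formation. The fallback sets out from 20 (and uses 24) and comes back to the route at 26; ring C is built by acyl transfer and cyclodehydration (Baker–Venkataraman route) and C3 is oxygenated afterwards. LiOH (THF/MeOH/H2O, 50 °C) should give (2R,3S)-2-Ar-7-(benzyloxy)-3-(TIPS-oxymethyl)-2,3-dihydro-1-benzofuran-4-carboxylic acid F5. EDC·HCl and DMAP (CH2Cl2) with phenol 24 should give the 2-acetyl-3,5-bis(benzyloxy)phenyl ester F6. KOH in pyridine (50 °C) should bring about the Baker–Venkataraman rearrangement to the 1,3-diketone F7, and p-TsOH (cat., toluene, 80 °C) should close it to the 5,7-bis(benzyloxy)flavone F8. Dimethyldioxirane (acetone/CH2Cl2, 0 °C) should give the flavone 2,3-epoxide F9, which with p-TsOH (cat.) should open to the 3-hydroxyflavone 26.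

Step 3. What may go wrong: poor anti/syn or facial selectivity, or slow turnover, of the iridium-catalysed transfer-hydrogenative coupling with this electron-rich aryl aldehyde. The fallback sets out from 2 and comes back to the route at 10; the two stereocentres are set by an auxiliary-controlled syn-aldol reaction, and steps 3 to 6 are bypassed. (4R)-4-Benzyl-1,3-oxazolidin-2-one would be acylated (n-BuLi, THF, −78 °C; methyl 4-chloro-4-oxobutanoate) to methyl 4-[(4R)-4-benzyl-2-oxo-1,3-oxazolidin-3-yl]-4-oxobutanoate F10. Its dibutylboron enolate (Bu2BOTf, i-Pr2NEt, CH2Cl2, −78 → 0 °C) should add to 2 to give the (R,R)-syn-aldol adduct F11. This should close (p-TsOH cat., toluene, rt) to the trans imide lactone (4R)-4-benzyl-3-{[(2R,3R)-2-Ar-5-oxooxolan-3-yl]carbonyl}-1,3-oxazolidin-2-one F12. NaBH4 (THF/H2O, 0 °C) should remove the auxiliary reductively to (4S,5R)-5-Ar-4-(hydroxymethyl)oxolan-2-one F13, and TIPSCl with imidazole (DMF) would give 10.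

Further compounds
F1 | step 12 | (2E,4E)-5-(benzyloxy)-5-[(4S,5R)-5-Ar-4-(TIPS-oxymethyl)-4,5-dihydrofuran-2-yl]penta-2,4-dien-1-ol | COc1cc([C@@H]2OC(/C(OCc3ccccc3)=C\C=C\CO)=C[C@H]2CO[Si](C(C)C)(C(C)C)C(C)C)ccc1OCc1ccccc1
F2 | step 12 | tert-butyldimethylsilyl ether of F1 | COc1cc([C@@H]2OC(/C(OCc3ccccc3)=C\C=C\CO[Si](C)(C)C(C)(C)C)=C[C@H]2CO[Si](C(C)C)(C(C)C)C(C)C)ccc1OCc1ccccc1
F3 | step 12 | (2R,3S)-2-Ar-7-(benzyloxy)-4-(tert-butyldimethylsilyloxymethyl)-3-(TIPS-oxymethyl)-2,3,3a,4-tetrahydro-1-benzofuran, 3a-H trans to 3-H and cis to 4-H | COc1cc([C@@H]2OC3=C(OCc4ccccc4)C=C[C@H](CO[Si](C)(C)C(C)(C)C)[C@@H]3[C@H]2CO[Si](C(C)C)(C(C)C)C(C)C)ccc1OCc1ccccc1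
F4 | step 12 | (2R,3S)-2-Ar-7-(benzyloxy)-4-(tert-butyldimethylsilyloxymethyl)-3-(TIPS-oxymethyl)-2,3-dihydro-1-benzofuran | COc1cc([C@@H]2Oc3c(OCc4ccccc4)ccc(CO[Si](C)(C)C(C)(C)C)c3[C@H]2CO[Si](C(C)C)(C(C)C)C(C)C)ccc1OCc1ccccc1
F5 | step 17 | (2R,3S)-2-Ar-7-(benzyloxy)-3-(TIPS-oxymethyl)-2,3-dihydro-1-benzofuran-4-carboxylic acid | COc1cc([C@@H]2Oc3c(OCc4ccccc4)ccc(C(=O)O)c3[C@H]2CO[Si](C(C)C)(C(C)C)C(C)C)ccc1OCc1ccccc1
F6 | step 17 | 2-acetyl-3,5-bis(benzyloxy)phenyl ester of F5 | COc1cc([C@@H]2Oc3c(OCc4ccccc4)ccc(C(=O)Oc4cc(OCc5ccccc5)cc(OCc5ccccc5)c4C(C)=O)c3[C@H]2CO[Si](C(C)C)(C(C)C)C(C)C)ccc1OCc1ccccc1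
F7 | step 17 | 1-[2,4-bis(benzyloxy)-6-hydroxyphenyl]-3-[(2R,3S)-2-Ar-7-(benzyloxy)-3-(TIPS-oxymethyl)-2,3-dihydro-1-benzofuran-4-yl]propane-1,3-dione | COc1cc([C@@H]2Oc3c(OCc4ccccc4)ccc(C(=O)CC(=O)c4c(O)cc(OCc5ccccc5)cc4OCc4ccccc4)c3[C@H]2CO[Si](C(C)C)(C(C)C)C(C)C)ccc1OCc1ccccc1
F8 | step 17 | 5,7-bis(benzyloxy)-2-[(2R,3S)-2-Ar-7-(benzyloxy)-3-(TIPS-oxymethyl)-2,3-dihydro-1-benzofuran-4-yl]-4H-chromen-4-one | COc1cc([C@@H]2Oc3c(OCc4ccccc4)ccc(-c4cc(=O)c5c(OCc6ccccc6)cc(OCc6ccccc6)cc5o4)c3[C@H]2CO[Si](C(C)C)(C(C)C)C(C)C)ccc1OCc1ccccc1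
F9 | step 17 | 2,3-epoxide of flavone F8, both epoxide diastereomers | COc1cc([C@@H]2Oc3c(OCc4ccccc4)ccc(C45OC4C(=O)c4c(OCc6ccccc6)cc(OCc6ccccc6)cc4O5)c3[C@H]2CO[Si](C(C)C)(C(C)C)C(C)C)ccc1OCc1ccccc1
F10 | step 3 | methyl 4-[(4R)-4-benzyl-2-oxo-1,3-oxazolidin-3-yl]-4-oxobutanoate | COC(=O)CCC(=O)N1[C@H](Cc2ccccc2)COC1=O
F11 | step 3 | methyl (3R)-3-[(R)-Ar(hydroxy)methyl]-4-[(4R)-4-benzyl-2-oxo-1,3-oxazolidin-3-yl]-4-oxobutanoate | COc1cc([C@H](O)[C@@H](CC(=O)OC)C(=O)N2[C@H](Cc3ccccc3)COC2=O)ccc1OCc1ccccc1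
F12 | step 3 | (4R)-4-benzyl-3-{[(2R,3R)-2-Ar-5-oxooxolan-3-yl]carbonyl}-1,3-oxazolidin-2-one | COc1cc([C@@H]2OC(=O)C[C@H]2C(=O)N3[C@H](Cc4ccccc4)COC3=O)ccc1OCc1ccccc1
F13 | step 3 | (4S,5R)-5-Ar-4-(hydroxymethyl)oxolan-2-one | COc1cc([C@@H]2OC(=O)C[C@H]2CO)ccc1OCc1ccccc1
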